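**Assumption:** Gardenin C as drawn (5,5'-dihydroxy-3',4',6,7,8-pentamethoxyflavone) is achiral, so there are no stereocenters to set. Every SMILES below is therefore stereo-free.

## Retrosynthetic overview
1. Target ⇒ 5-OMe/5'-OBn-protected flavone, via a final peri-demethylation and debenzylation.
2. Flavone ⇒ chromone **8** + aryl boronic acid **10**. The C2–C1' bond forms by a radical (Minisci-type) arylation of the protonated chromone.
3. Chromone **8** ⇒ pentaoxygenated acetophenone **7** ⇒ pentamethoxybenzene **6** ⇒ 2,3,5-trimethoxybenzoquinone ⇒ 2,3-dimethoxyquinone ⇒ 2,3-dimethoxyphenol ⇒ veratrole ⇒ catechol.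
4. Boronic acid **10** ⇒ Ir-catalysed, sterically controlled C5–H borylation of the benzyl ether of 2,3-dimethoxyphenol.
5. Ring order: A ring (quinone functionalisation), then pyranone C ring, then B ring attached last by the radical coupling.

## Route

**Step 1**
Reactants: **1** catechol
Product: **2** veratrole (1,2-dimethoxybenzene)
Conditions: Me2SO4, K2CO3, acetone, reflux
Reagents that add atoms: Me2SO4 (COS(=O)(=O)OC)
Why: Double Williamson O-methylation of the catechol.

**Step 2**
Reactants: **2**
Product: **3** 2,3-dimethoxyphenol
Conditions: n-BuLi, THF, 0 °C→rt; B(OMe)3, –78→0 °C; then H2O2, AcOH, 0 °C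
Reagents that add atoms: H2O2 (OO, supplies the phenol O)
Why: Ortho-lithiation between the two OMe groups (directed metalation), then oxidative borate-to-phenol conversion, places the third contiguous oxygen.

**Step 3**
Reactants: **3**
Product: **4** 2,3-dimethoxy-1,4-benzoquinone
Conditions: Fremy's salt, KH2PO4, acetone/H2O, rt
Reagents that add atoms: Fremy's salt K2[ON(SO3)2] (O=N(S(=O)(=O)O[K])S(=O)(=O)O[K]) and H2O (O)
Why: Teuber oxidation puts the new C=O para to the phenol OH; C4 is the only free para position.

**Step 4**
Reactants: **4**
Product: **5** 2,3,5-trimethoxy-1,4-benzoquinone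
Conditions: MeOH, cat. H2SO4, rt; then Ag2O, CH2Cl2, rt
Reagents that add atoms: MeOH (CO)
Why: Proposed new method: acid-catalysed oxa-Michael addition of MeOH to the protonated quinone, then Ag2O reoxidation of the resulting hydroquinone. The closest known reaction is the addition of alcohols to quinones followed by reoxidation. C5 and C6 are equivalent by symmetry, so there is no regiochemistry issue, and the only free C–H ends up where the acetyl group goes next.

**Step 5**
Reactants: **5**
Product: **6** 1,2,3,4,5-pentamethoxybenzene
Conditions: Na2S2O4, THF/H2O, rt; then Me2SO4, KOH(aq), Bu4NBr, 0 °C→rt (one pot)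
Reagents that add atoms: Me2SO4 (COS(=O)(=O)OC)
Why: Reductive methylation of the quinone (dithionite, then Williamson) gives the contiguous pentaoxygenated ring with one C–H.

**Step 6**
Reactants: **6**
Product: **7** 1-(2-hydroxy-3,4,5,6-tetramethoxyphenyl)ethan-1-one
Conditions: AcCl, AlCl3, CH2Cl2, 0 °C→rt
Reagents that add atoms: AcCl (CC(=O)Cl)
Why: Friedel–Crafts acylation at the lone C–H, with AlCl3 chelation cleaving one ortho OMe to give the H-bonded 2'-hydroxyketone. The two ortho positions are equivalent, so only one product forms.

**Step 7**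
Reactants: **7**
Product: **8** 5,6,7,8-tetramethoxy-4H-chromen-4-one
Conditions: DMF-DMA, toluene, 100 °C; then 2 M HCl, MeOH, 60 °C
Reagents that add atoms: DMF-DMA (CN(C)C(OC)OC), which supplies C2 as a CH
Why: Enaminone formation followed by acid-mediated cyclisation and loss of Me2NH is the standard 2-unsubstituted chromone synthesis.

**Step 8**
Reactants: **3**
Product: **9** 1-(benzyloxy)-2,3-dimethoxybenzene
Conditions: BnBr, K2CO3, DMF, 25 °C
Reagents that add atoms: BnBr (BrCc1ccccc1)
Why: Williamson etherification masks the future 5'-OH as a benzyl ether.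

**Step 9**
Reactants: **9**
Product: **10** (3-(benzyloxy)-4,5-dimethoxyphenyl)boronic acid
Conditions: [Ir(OMe)(cod)]2 (1.5 mol%), dtbpy (3 mol%), B2pin2, THF, 80 °C; then NaIO4, NH4OAc, acetone/H2O, 25 °C
Reagents that add atoms: B2pin2 (CC1(C)OB(OC1(C)C)B1OC(C)(C)C(C)(C)O1), which supplies B
Why: Ir-catalysed C–H borylation is sterically controlled and goes to C5, the only position with no ortho substituent. That is the position para to the central OMe, which SEAr cannot reach; periodate then cleaves the pinacol ester.

**Step 10**
Reactants: **8** chromone and **10** boronic acid (3 equiv)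
Product: **11** 2-(3-benzyloxy-4,5-dimethoxyphenyl)-5,6,7,8-tetramethoxychromone
Conditions: AgNO3 (20 mol%), K2S2O8 (3 equiv), TFA (2 equiv), CH2Cl2/H2O 1:1, 40 °C
Reagents that add atoms: none
Why: Proposed new method: TFA protonates the chromone to a 4-hydroxybenzopyrylium ion, which is an electrophilic heteroarene. Ag(I)/persulfate oxidises the boronic acid to a nucleophilic aryl radical, which adds at C2 (largest LUMO coefficient), giving an α-keto radical at C3. Oxidation and loss of H+ then restore the pyranone, so the C2–C1' bond forms in a radical step and the flavone is formed directly. The closest known reactions are Minisci-type arylation of heteroarenes with arylboronic acids and Meerwein arylation of enones.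

**Step 11**
Reactants: **11**
Product: **12** Gardenin C
Conditions: BCl3 (4 equiv), pentamethylbenzene (3 equiv), CH2Cl2, –78→0 °C, then MeOH quench
Reagents that add atoms: none
Why: BCl3 cleaves the carbonyl-chelated peri 5-OMe selectively, and the benzyl ether is removed with pentamethylbenzene as cation scavenger (Lewis-acid O-demethylation and debenzylation). The 6-, 7-, 8-, 3'- and 4'-OMe groups are not chelated and survive at low temperature.

## Compound list
1 | catechol | Oc1ccccc1O | starting material
2 | veratrole | COc1ccccc1OC | intermediate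
3 | 2,3-dimethoxyphenol | COc1cccc(O)c1OC | intermediate
4 | 2,3-dimethoxy-1,4-benzoquinone | COC1=C(OC)C(=O)C=CC1=O | intermediate
5 | 2,3,5-trimethoxy-1,4-benzoquinone | COC1=CC(=O)C(OC)=C(OC)C1=O | intermediate
6 | 1,2,3,4,5-pentamethoxybenzene | COc1cc(OC)c(OC)c(OC)c1OC | intermediate
7 | 1-(2-hydroxy-3,4,5,6-tetramethoxyphenyl)ethanone | CC(=O)c1c(O)c(OC)c(OC)c(OC)c1OC | intermediate
8 | 5,6,7,8-tetramethoxychromone | O=c1ccoc2c(OC)c(OC)c(OC)c(OC)c12 | intermediate
9 | 1-(benzyloxy)-2,3-dimethoxybenzene | COc1cccc(OCc2ccccc2)c1OC | intermediate
10 | (3-(benzyloxy)-4,5-dimethoxyphenyl)boronic acid | COc1cc(B(O)O)cc(OCc2ccccc2)c1OC | intermediate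
11 | 2-(3-benzyloxy-4,5-dimethoxyphenyl)-5,6,7,8-tetramethoxychromone | COc1cc(-c2cc(=O)c3c(OC)c(OC)c(OC)c(OC)c3o2)cc(OCc2ccccc2)c1OC | intermediate
12 | Gardenin C | COc1cc(-c2cc(=O)c3c(O)c(OC)c(OC)c(OC)c3o2)cc(O)c1OC | target

## Totals
Total steps: 11. Longest linear sequence: 9 (1→2→3→4→5→6→7→8→11→12).

## Three steps most likely to fail
1. **Step 10, radical C2-arylation.** Risks are C3 attack, oxidative loss of the electron-rich arenes, and protodeboronation. Fallback: Pd(II)-catalysed oxidative C2–H arylation of chromone **8** with boronic acid **10** (Pd(OAc)2, Cu(II) or benzoquinone oxidant), a two-electron organometallic route.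
2. **Step 4, MeOH addition and reoxidation on a deactivated dialkoxyquinone.** Fallback: Thiele–Winter acetoxylation of **4** (Ac2O, cat. H2SO4), then methanolysis and exhaustive methylation, giving **6** directly by an electrophilic acetoxylation route.
3. **Step 11, chemoselective deprotection.** BCl3 could also cleave 4'-OMe next to the freed 5'-O. Fallback: demethylate chromone **8** selectively at 5-OMe before the coupling, couple the 5-hydroxychromone, and remove the benzyl group last by H2, Pd/C.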